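## Structural features

Irigenin is an isoflavone: a benzo ring A fused to a 4-pyranone ring C (4H-chromen-4-one), with an aryl ring B attached to C3 by a single C3–C1' bond. The molecule has no stereocentre, so none stand next to each other and none has to be set. Ring A is substituted everywhere except C8: OH at C5 (hydrogen-bonded to the C4 carbonyl), OMe at C6, OH at C7. Ring B carries OH at C3' and OMe at C4' and C5'. The fragile parts are the three free phenols on electron-rich rings (oxidised in base and air), ring C (opened at C2 by hydroxide and other hard nucleophiles), and the three methyl ethers, which must stay distinct from the three hydroxyls. The difficulty is regiochemical: the methoxy group must end at C6 and not C8, although the two oxygens ortho to the ring-A carbonyl are equivalent in any symmetric ring-A precursor, and ring B must sit on C3 and not C2. The key step uses C3, which carries both ring B and the C4 carbonyl: as a benzylic carbon it can bear positive charge shared with ring B (the C4' methoxy is para) and so accept the ring-A aroyl carbon C4 from its neighbour, which becomes C2 at the aldehyde level. This donor effect is weaker than in a plain 4-methoxyphenyl ring, because the C3' and C5' oxygens twist the C4' methoxy out of plane and withdraw inductively, so the precursor must offer the cation no other escape.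

## Logic of the disconnections

21 to 20: the three benzylic O–CH2 bonds on O5, O7 and O3' are cut. Benzyl keeps hydroxyl and methoxy oxygens distinct throughout and comes off under neutral conditions that spare ring C and the methyl ethers. The gain is that every earlier step runs on non-phenolic material. The demand is hydrogenolysis that does not saturate C2=C3.

20 to 18: the O1–C2 bond of ring C is cut and the oxygen that becomes O1 is returned to its acetal. Ring C is an aryl enol ether of a 1,3-dicarbonyl unit and forms by dehydration. The gain is an open-chain 2-aryl-3-oxopropanal. The demand is that only one of the two ortho oxygens of ring A can be freed: one is an acid-labile acetal, the other a benzyl ether, and one acid treatment must unmask and dehydrate.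

18 to 17 (key): the C3–C4 bond is cut, C4 is rejoined to the carbon that is C2, and C2 and C3 are tied by an oxirane oxygen. This retro-1,2-shift turns the branched 2-aryl-1,3-dicarbonyl chain into the linear 1,3-diarylpropane chain of a chalcone. The gain is that all ring-C carbons come from a methyl ketone and a benzaldehyde, with no arylacetic acid and no one-carbon insertion. The demand is ionisation only at the ring-B carbon, migration only of the aroyl group, and an acetal that survives the Lewis acid long enough.

17 to 16: both C–O bonds of the oxirane are cut to give the enone. The gain is an achiral precursor. The demand is a nucleophilic oxidant that leaves the electron-rich rings alone; the relative configuration does not matter later.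

16 to 12 and 14: the Cα=Cβ bond is cut (aldol condensation). The gain is two aromatic halves of similar size joined convergently. The demand is that a ketone with two ortho substituents enolises and condenses, and that all protecting groups tolerate hydroxide.

14 to 13 and 2: the O–benzyl bond is cut; 13 already has the ring-B oxygen pattern with the one free hydroxyl in the right place.

12 to 9 and 10, then 9 to 7 and 8: the aryl–acyl bond is cut, then the acetal O–CH2 bond. The carbon to be acylated lies between the acetal oxygen and a benzyloxy group, the position a directed metalation reaches, so the acetal serves as directing group and later as the one acid-labile group. The gain is the symmetric 7, whose two ortho carbons are identical, so no regiochemistry arises. The demand is ring lithiation faster than benzylic deprotonation, and a single addition to the acyl donor.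

7 to 5: the phenolic C–O bond is replaced by a C–CHO bond (retro-Baeyer–Villiger). A 1,2,3,5-tetraoxygenated benzene is not a common building block, while the 3,4,5-trioxygenated benzoate is. The demand is aryl migration in preference to hydride migration.

5 to 4 to 3 to 1 and 2: two oxidation-level changes and two O–benzyl cuts, the latter made in one operation with two equivalents of 2. 1 already has the methyl ether between two hydroxyls, which is the C5/C6/C7 pattern of 21.

## Other disconnections considered

Alternative 1: The cut is through ring A at C5–C6 and C7–C8, leaving the monocyclic pyranone ester A1, which already holds ring B, the C4 carbonyl, a methyl group (future C8) and an ester (future C5). The forward key step would use excess LiN(SiMe3)2 to deprotonate the methyl group, acylate the anion with A2 (which supplies C6, C7 and the C6 methoxy) and let the new enolate close onto the ester, giving A3. In its favour, the methoxy group arrives on its own carbon, so the C6/C8 question never arises; ring A needs no protecting group, and A3 is one hydrogenolysis from 21. On structure and on step economy this plan is the better one: it is more convergent and probably several steps shorter, with no Baeyer–Villiger detour. Against it here, A1 has an unsubstituted, electrophilic ring carbon next to the ring oxygen that amide bases and enolates can attack with ring opening; three acidic sites must be handled in sequence; A2 can self-condense under the same base; and A1 itself needs an arylacetyl unit of ring B. On mechanism the chosen plan is the safer one, since it rests on one cationic shift and otherwise routine steps, where this cascade passes through several anions on a base-sensitive heterocycle. The final deprotection is equal in kind and simpler in the alternative.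

Alternative 2: The cut is the C5–O bond. The 5-deoxy isoflavone A4 would be borylated at C5–H with [Ir(OMe)(cod)]2, AsPh3 and B2pin2 under direction by the C4 carbonyl, and the C–B bond oxidised with NaBO3 in the same flask to give A5. In its favour, ring A then needs only three oxygens and has a single oxygen ortho to the carbonyl, so ring C can close only one way and no acetal is needed. On supply of ring A and on step count this plan is the better one, probably by two or three steps, and the last step is equal (hydrogenolysis). Against it here, C5–H lies between C4a and the C6 methoxy, and such flanked C–H bonds are the slow ones in iridium borylation. The unhindered C–H bonds of the two benzyl groups, C2–H of ring C and C8–H are competing sites, and the enone of ring C could be reduced by boron hydride species. The chosen plan fixes every oxygen before the rings are joined and takes its regiochemistry from cation stability; the alternative needs a directing effect to override a steric preference. It also needs a precious-metal catalyst and a diboron reagent.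

Alternative 3: The cut is C4–C4a. The acrylic acid A6, an enol ether of a symmetric ring-A phenol, would be converted to its chloride A7, and SnCl4 would acylate the ring carbon ortho to the ether oxygen, closing ring C to A8, which is the same compound as 20. In its favour, the two ortho carbons of the symmetric ether are equivalent, so one regioisomer is expected without differentiated protection or an epoxide; on this point it is the better plan, and the end game is equal. Against it here, SnCl4 and acid chloride formation must be survived by three benzyl ethers and an acid-sensitive β-aryloxyacrylate that can fragment back to phenol. The acylation site is flanked on both sides, the aryloxy group must be cis to the acyl chloride, and ring B must enter as an arylacetic acid, which costs a homologation of the benzaldehyde. On mechanism the closure is simple but runs under conditions hostile to the protecting groups, where the chosen shift needs only a brief exposure to BF3. On step count the two plans are about equal.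

Key step: step 10

Remarks on the chemistry:
- 1, 2, 8, 10 and 13 are taken as purchasable.
- Step 1 consumes two equivalents of 2, one for each of the two equivalent phenols of 1; the second equivalent is entered on the line of reagents that add atoms.
- 15 and 17 are racemic, with one enantiomer drawn; the oxirane descriptors (2R,3S)/(2S,3R) correspond to the trans epoxide.
- Ring A is named with lowest locants, 2,4-bis(benzyloxy)-3-methoxy-6-(methoxymethoxy)phenyl; counted from the other ortho carbon the same group reads 4,6-bis(benzyloxy)-5-methoxy-2-(methoxymethoxy)phenyl.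
- Design of 17: the acetal sits on the oxygen that becomes O1 and benzyl on the other three, and the two acetyl carbons enter by metalation ortho to that acetal. This is shorter than a formylation, Grignard addition and oxidation sequence, which is kept as a fallback.

## Steps

Step 1
Reactants: 1 methyl 3,5-dihydroxy-4-methoxybenzoate; 2 benzyl bromide
Product: 3 methyl 3,5-bis(benzyloxy)-4-methoxybenzoate
Conditions: BnBr (2.4 equiv in all), K2CO3, DMF, 60 °C
Reagents that add atoms: benzyl bromide (second equivalent, the same compound as 2), BrCc1ccccc1
Why: Double Williamson O-benzylation: each of the two equivalent phenols takes one benzyl group, so two equivalents of 2 are consumed; the ester and the flanked methyl ether are inert to K2CO3 in DMF.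

Step 2
Reactants: 3 methyl 3,5-bis(benzyloxy)-4-methoxybenzoate
Product: 4 [3,5-bis(benzyloxy)-4-methoxyphenyl]methanol
Conditions: LiAlH4, THF, 0 °C to rt
Reagents that add atoms: none
Why: Hydride reduction of an aryl ester to the benzylic alcohol; benzyl and methyl aryl ethers do not react with LiAlH4.

Step 3
Reactants: 4 [3,5-bis(benzyloxy)-4-methoxyphenyl]methanol
Product: 5 3,5-bis(benzyloxy)-4-methoxybenzaldehyde
Conditions: activated MnO2 (excess), CH2Cl2, rt
Reagents that add atoms: none
Why: MnO2 oxidises benzylic alcohols selectively and should stop at the aldehyde; the ethers are untouched.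

Step 4
Reactants: 5 3,5-bis(benzyloxy)-4-methoxybenzaldehyde
Product: 7 3,5-bis(benzyloxy)-4-methoxyphenol, via 3,5-bis(benzyloxy)-4-methoxyphenyl formate 6 (not isolated)
Conditions: mCPBA, CH2Cl2, 0 °C to rt; Na2SO3 wash; then K2CO3 (cat.), MeOH, rt
Reagents that add atoms: 3-chloroperoxybenzoic acid (mCPBA), OOC(=O)c1cccc(Cl)c1
Why: Baeyer–Villiger (Dakin-type) oxidation: in the Criegee adduct the electron-rich trialkoxyaryl group should migrate in preference to hydride and give formate 6, which mild methanolysis cleaves to the phenol. The peracid is destroyed before the phenol is released, so that it is not oxidised further.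

Step 5
Reactants: 7 3,5-bis(benzyloxy)-4-methoxyphenol; 8 chloromethyl methyl ether
Product: 9 1,3-bis(benzyloxy)-2-methoxy-5-(methoxymethoxy)benzene
Conditions: MOMCl, i-Pr2NEt, CH2Cl2, 0 °C to rt
Reagents that add atoms: none
Why: O-alkylation of the phenol by the α-chloro ether; the acetal serves first as directing group for metalation and later as the only acid-labile group among benzyl ethers.

Step 6
Reactants: 9 1,3-bis(benzyloxy)-2-methoxy-5-(methoxymethoxy)benzene; 10 N-methoxy-N-methylacetamide
Product: 12 1-[2,4-bis(benzyloxy)-3-methoxy-6-(methoxymethoxy)phenyl]ethan-1-one, via [2,4-bis(benzyloxy)-3-methoxy-6-(methoxymethoxy)phenyl]lithium 11 (not isolated)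
Conditions: n-BuLi, THF, −20 to 0 °C; then 10, −78 °C to rt; aq. NH4Cl
Reagents that add atoms: none
Why: Directed ortho-metalation: the two ring hydrogens are equivalent and each lies between the acetal oxygen and a benzyloxy oxygen, which together coordinate the base and acidify that C–H bond. Aryllithium 11 should add once to the Weinreb amide, because the chelated tetrahedral adduct persists until work-up (Weinreb ketone synthesis).

Step 7
Reactants: 13 3-hydroxy-4,5-dimethoxybenzaldehyde; 2 benzyl bromide
Product: 14 3-(benzyloxy)-4,5-dimethoxybenzaldehyde
Conditions: BnBr, K2CO3, DMF, 60 °C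
Reagents that add atoms: none
Why: Williamson O-benzylation of the single phenol; the aldehyde is not affected.

Step 8
Reactants: 12 1-[2,4-bis(benzyloxy)-3-methoxy-6-(methoxymethoxy)phenyl]ethan-1-one; 14 3-(benzyloxy)-4,5-dimethoxybenzaldehyde
Product: 16 (E)-3-[3-(benzyloxy)-4,5-dimethoxyphenyl]-1-[2,4-bis(benzyloxy)-3-methoxy-6-(methoxymethoxy)phenyl]prop-2-en-1-one, via β-hydroxy ketone aldol adduct 15 (not isolated)
Conditions: KOH (50% aq.), EtOH–THF, rt
Reagents that add atoms: none
Why: Claisen–Schmidt condensation: the methyl ketone enolate adds to the non-enolisable aldehyde, and aldol 15 loses water by an E1cB path to the conjugated E-enone, the more stable geometry. Acetal and benzyl ethers are stable to hydroxide.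

Step 9
Reactants: 16 (E)-3-[3-(benzyloxy)-4,5-dimethoxyphenyl]-1-[2,4-bis(benzyloxy)-3-methoxy-6-(methoxymethoxy)phenyl]prop-2-en-1-one
Product: 17 rac-[(2R,3S)-3-[3-(benzyloxy)-4,5-dimethoxyphenyl]oxiran-2-yl][2,4-bis(benzyloxy)-3-methoxy-6-(methoxymethoxy)phenyl]methanone (trans epoxide)
Conditions: 30% H2O2, aq. NaOH, MeOH–THF, 0 °C to rt
Reagents that add atoms: hydrogen peroxide, OO
Why: Weitz–Scheffer nucleophilic epoxidation: hydroperoxide adds to the β-carbon and the enolate closes the oxirane with loss of hydroxide. Rotation in the enolate before closure sets the two new stereocentres trans to each other (racemic), and alkaline H2O2 does not attack the electron-rich rings or the ethers.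

Step 10
Reactants: 17 rac-[(2R,3S)-3-[3-(benzyloxy)-4,5-dimethoxyphenyl]oxiran-2-yl][2,4-bis(benzyloxy)-3-methoxy-6-(methoxymethoxy)phenyl]methanone
Product: 18 (Z)-2-[3-(benzyloxy)-4,5-dimethoxyphenyl]-1-[2,4-bis(benzyloxy)-3-methoxy-6-(methoxymethoxy)phenyl]-3-hydroxyprop-2-en-1-one (enol form of the formyl ketone)
Conditions: BF3·OEt2 (2–3 equiv), dry CH2Cl2, −20 to 0 °C, short time; aq. NaHCO3
Reagents that add atoms: none
Why: BF3 binds the oxirane oxygen and the C–O bond at the carbon carrying ring B lengthens, because positive charge there is benzylic and shared with ring B, whereas ionisation at the other carbon would place charge next to the carbonyl group. The ring-A aroyl group on the neighbouring carbon then shifts with its bonding pair to this electron-poor carbon (semipinacol-type acyl 1,2-shift), making the C3–C4 bond of the future chromone, and the oxygen left on the former α-carbon becomes the C2 aldehyde; loss of BF3 on work-up and tautomerisation give the hydrogen-bonded Z-enol. The closest known reaction type is the Lewis-acid rearrangement of 2'-alkoxychalcone epoxides to 2-aryl-3-oxopropanals by acyl migration. No ring closes and no stereocentre is made; both oxirane stereocentres disappear, so any cis epoxide in 17 would converge on the same product. Three selectivities are needed: opening at the ring-B carbon only, migration of the aroyl group and not of hydride (which would lead to a 1,2-diketone) or capture by fluoride, and no attack of a ring-A ortho oxygen on the cation. The first is secured by ring B, the second by the high migratory aptitude of an electron-rich aroyl group whose C–C bond can lie anti to the breaking C–O bond, and the third by keeping both ortho oxygens as ethers under anhydrous conditions at low temperature for a short time. Loss of the acetal after the shift would be harmless, since it only anticipates step 11.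

Step 11
Reactants: 18 (Z)-2-[3-(benzyloxy)-4,5-dimethoxyphenyl]-1-[2,4-bis(benzyloxy)-3-methoxy-6-(methoxymethoxy)phenyl]-3-hydroxyprop-2-en-1-one
Product: 20 5,7-bis(benzyloxy)-3-[3-(benzyloxy)-4,5-dimethoxyphenyl]-6-methoxy-4H-chromen-4-one, via demethoxymethylated phenol 19 (not isolated)
Conditions: conc. HCl (cat.), MeOH–THF, 50 °C
Reagents that add atoms: none
Why: Acidic methanol removes the acetal by transacetalisation, and the freed phenol of 19 adds to the aldehyde carbon and loses water to give the aromatic pyranone ring C (chromone ring closure by cyclodehydration). The other ortho oxygen stays benzylated and cannot close, which places the methoxy group at C6 and not C8.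

Step 12
Reactants: 20 5,7-bis(benzyloxy)-3-[3-(benzyloxy)-4,5-dimethoxyphenyl]-6-methoxy-4H-chromen-4-one
Product: 21 irigenin, 5,7-dihydroxy-3-(3-hydroxy-4,5-dimethoxyphenyl)-6-methoxy-4H-chromen-4-one
Conditions: H2 (1 atm), 10% Pd/C, EtOAc–MeOH, rt
Reagents that add atoms: none
Why: Catalytic hydrogenolysis of the three benzyl aryl ethers; the methyl ethers are inert, and the reaction is stopped after uptake of three equivalents of hydrogen so that the C2=C3 bond is kept.

## Compound list

1 | methyl 3,5-dihydroxy-4-methoxybenzoate | COC(=O)c1cc(O)c(OC)c(O)c1 | starting material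
2 | benzyl bromide | BrCc1ccccc1 | starting material
3 | methyl 3,5-bis(benzyloxy)-4-methoxybenzoate | COC(=O)c1cc(OCc2ccccc2)c(OC)c(OCc2ccccc2)c1 | intermediate
4 | [3,5-bis(benzyloxy)-4-methoxyphenyl]methanol | OCc1cc(OCc2ccccc2)c(OC)c(OCc2ccccc2)c1 | intermediate
5 | 3,5-bis(benzyloxy)-4-methoxybenzaldehyde | O=Cc1cc(OCc2ccccc2)c(OC)c(OCc2ccccc2)c1 | intermediate
6 | 3,5-bis(benzyloxy)-4-methoxyphenyl formate | O=COc1cc(OCc2ccccc2)c(OC)c(OCc2ccccc2)c1 | intermediate
7 | 3,5-bis(benzyloxy)-4-methoxyphenol | Oc1cc(OCc2ccccc2)c(OC)c(OCc2ccccc2)c1 | intermediate
8 | chloromethyl methyl ether | COCCl | starting material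
9 | 1,3-bis(benzyloxy)-2-methoxy-5-(methoxymethoxy)benzene | COCOc1cc(OCc2ccccc2)c(OC)c(OCc2ccccc2)c1 | intermediate
10 | N-methoxy-N-methylacetamide | CC(=O)N(C)OC | starting material
11 | [2,4-bis(benzyloxy)-3-methoxy-6-(methoxymethoxy)phenyl]lithium | [Li]c1c(OCOC)cc(OCc2ccccc2)c(OC)c1OCc1ccccc1 | intermediate
12 | 1-[2,4-bis(benzyloxy)-3-methoxy-6-(methoxymethoxy)phenyl]ethan-1-one | CC(=O)c1c(OCOC)cc(OCc2ccccc2)c(OC)c1OCc1ccccc1 | intermediate
13 | 3-hydroxy-4,5-dimethoxybenzaldehyde | COc1cc(C=O)cc(O)c1OC | starting material
14 | 3-(benzyloxy)-4,5-dimethoxybenzaldehyde | COc1cc(C=O)cc(OCc2ccccc2)c1OC | intermediate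
15 | rac-3-[3-(benzyloxy)-4,5-dimethoxyphenyl]-1-[2,4-bis(benzyloxy)-3-methoxy-6-(methoxymethoxy)phenyl]-3-hydroxypropan-1-one (one enantiomer drawn) | O=C(C[C@@H](O)c1cc(OC)c(OC)c(OCc2ccccc2)c1)c1c(OCOC)cc(OCc2ccccc2)c(OC)c1OCc1ccccc1 | intermediate
16 | (E)-3-[3-(benzyloxy)-4,5-dimethoxyphenyl]-1-[2,4-bis(benzyloxy)-3-methoxy-6-(methoxymethoxy)phenyl]prop-2-en-1-one | O=C(/C=C/c1cc(OC)c(OC)c(OCc2ccccc2)c1)c1c(OCOC)cc(OCc2ccccc2)c(OC)c1OCc1ccccc1 | intermediate
17 | rac-[(2R,3S)-3-[3-(benzyloxy)-4,5-dimethoxyphenyl]oxiran-2-yl][2,4-bis(benzyloxy)-3-methoxy-6-(methoxymethoxy)phenyl]methanone, trans (one enantiomer drawn) | O=C([C@@H]1O[C@H]1c1cc(OC)c(OC)c(OCc2ccccc2)c1)c1c(OCOC)cc(OCc2ccccc2)c(OC)c1OCc1ccccc1 | intermediate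
18 | (Z)-2-[3-(benzyloxy)-4,5-dimethoxyphenyl]-1-[2,4-bis(benzyloxy)-3-methoxy-6-(methoxymethoxy)phenyl]-3-hydroxyprop-2-en-1-one | O/C=C(/c1cc(OC)c(OC)c(OCc2ccccc2)c1)C(=O)c1c(OCOC)cc(OCc2ccccc2)c(OC)c1OCc1ccccc1 | intermediate
19 | (Z)-1-[2,4-bis(benzyloxy)-6-hydroxy-3-methoxyphenyl]-2-[3-(benzyloxy)-4,5-dimethoxyphenyl]-3-hydroxyprop-2-en-1-one | O/C=C(/c1cc(OC)c(OC)c(OCc2ccccc2)c1)C(=O)c1c(O)cc(OCc2ccccc2)c(OC)c1OCc1ccccc1 | intermediate
20 | 5,7-bis(benzyloxy)-3-[3-(benzyloxy)-4,5-dimethoxyphenyl]-6-methoxy-4H-chromen-4-one | O=c1c(-c2cc(OC)c(OC)c(OCc3ccccc3)c2)coc2cc(OCc3ccccc3)c(OC)c(OCc3ccccc3)c12 | intermediate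
21 | irigenin, 5,7-dihydroxy-3-(3-hydroxy-4,5-dimethoxyphenyl)-6-methoxy-4H-chromen-4-one | COc1cc(-c2coc3cc(O)c(OC)c(O)c3c2=O)cc(O)c1OC | target

## Step count and risks

Total: 12 steps. Longest linear sequence: 11 steps (steps 1 to 6 and 8 to 12, from 1 to 21); step 7 is a one-step side branch.

Least certain steps:

Step 10 (key step). The acetal may be lost under BF3 before the shift, after which the ortho oxygen can capture the benzylic cation and close a flavanonol-type ring. Ionisation may also be slow, because the para methoxy group of ring B is twisted by its two neighbours and the meta oxygens withdraw inductively, so that fluoride transfer or a hydride shift competes. The fallback sets out from 16 and changes the migrating group. Oxidative 1,2-aryl shift of the chalcone with PhI(OAc)2, HC(OMe)3 and catalytic H2SO4 in MeOH, in which ring B moves from the β- to the α-carbon, should give rac-2-[3-(benzyloxy)-4,5-dimethoxyphenyl]-1-[2,4-bis(benzyloxy)-3-methoxy-6-(methoxymethoxy)phenyl]-3,3-dimethoxypropan-1-one F1. Warming F1 with HCl in MeOH removes the acetal groups and closes ring C, and the fallback comes back to the route at 20.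

Step 6. n-BuLi may deprotonate a benzylic OCH2 group, followed by Wittig rearrangement, or the hindered aryllithium may take a proton from the acetyl donor and return 9. The fallback sets out from 7 and uses no organolithium. Magnesium-mediated ortho-formylation (MgCl2, Et3N, paraformaldehyde, MeCN, reflux) should give 2,4-bis(benzyloxy)-6-hydroxy-3-methoxybenzaldehyde F2. Protection with MOMCl and i-Pr2NEt gives 2,4-bis(benzyloxy)-3-methoxy-6-(methoxymethoxy)benzaldehyde F3, and addition of MeMgBr gives rac-1-[2,4-bis(benzyloxy)-3-methoxy-6-(methoxymethoxy)phenyl]ethan-1-ol F4. Oxidation with Dess–Martin periodinane returns to the route at 12.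

Step 9. Conjugate addition of hydroperoxide may be slow on an enone whose β-carbon carries an electron-rich ring, leaving time for retro-aldol cleavage in the alkaline medium. The fallback sets out from 9 and 14 and builds the oxirane by C–C bond formation. Lithiation of 9 as in step 6 and acylation with 2-chloro-N-methoxy-N-methylacetamide should give 2-chloro-1-[2,4-bis(benzyloxy)-3-methoxy-6-(methoxymethoxy)phenyl]ethan-1-one F5. Darzens condensation of F5 with 14 (NaOMe, MeOH–THF, 0 °C) comes back to the route at 17, bypassing 16.

Step 11. Retro-Claisen loss of the formyl carbon may precede ring closure in acidic methanol, or acetalisation of the aldehyde may slow the closure. The fallback sets out from 18 and locks the formyl carbon first. Condensation with Me2NH (THF, rt) should give (E)-2-[3-(benzyloxy)-4,5-dimethoxyphenyl]-1-[2,4-bis(benzyloxy)-3-methoxy-6-(methoxymethoxy)phenyl]-3-(dimethylamino)prop-2-en-1-one F6. HCl in MeOH then removes the acetal, and the phenol displaces the amine by addition–elimination, coming back to the route at 20.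

Step 12. The C2=C3 bond of ring C may be saturated, or the reaction may stall through adsorption of the polyphenol on the catalyst. The fallback sets out from 20 and uses Lewis-acid dealkylation in place of hydrogenation: BCl3 with pentamethylbenzene as cation scavenger in CH2Cl2 at −78 °C should cleave the three benzyl ethers while the methyl ethers stay, and comes back to the route at 21 with no new compound.

## Further compounds

F1 | step 10 | rac-2-[3-(benzyloxy)-4,5-dimethoxyphenyl]-1-[2,4-bis(benzyloxy)-3-methoxy-6-(methoxymethoxy)phenyl]-3,3-dimethoxypropan-1-one (one enantiomer drawn) | COC(OC)[C@@H](c1cc(OC)c(OC)c(OCc2ccccc2)c1)C(=O)c1c(OCOC)cc(OCc2ccccc2)c(OC)c1OCc1ccccc1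
F2 | step 6 | 2,4-bis(benzyloxy)-6-hydroxy-3-methoxybenzaldehyde | O=Cc1c(O)cc(OCc2ccccc2)c(OC)c1OCc1ccccc1
F3 | step 6 | 2,4-bis(benzyloxy)-3-methoxy-6-(methoxymethoxy)benzaldehyde | O=Cc1c(OCOC)cc(OCc2ccccc2)c(OC)c1OCc1ccccc1
F4 | step 6 | rac-1-[2,4-bis(benzyloxy)-3-methoxy-6-(methoxymethoxy)phenyl]ethan-1-ol (one enantiomer drawn) | C[C@H](O)c1c(OCOC)cc(OCc2ccccc2)c(OC)c1OCc1ccccc1
F5 | step 9 | 2-chloro-1-[2,4-bis(benzyloxy)-3-methoxy-6-(methoxymethoxy)phenyl]ethan-1-one | ClCC(=O)c1c(OCOC)cc(OCc2ccccc2)c(OC)c1OCc1ccccc1
F6 | step 11 | (E)-2-[3-(benzyloxy)-4,5-dimethoxyphenyl]-1-[2,4-bis(benzyloxy)-3-methoxy-6-(methoxymethoxy)phenyl]-3-(dimethylamino)prop-2-en-1-one | CN(C)/C=C(\c1cc(OC)c(OC)c(OCc2ccccc2)c1)C(=O)c1c(OCOC)cc(OCc2ccccc2)c(OC)c1OCc1ccccc1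
F0 | step 12 | none | none
A1 | alternative 1 | methyl 5-[3-(benzyloxy)-4,5-dimethoxyphenyl]-2-methyl-4-oxo-4H-pyran-3-carboxylate | COC(=O)c1c(C)occ(-c2cc(OC)c(OC)c(OCc3ccccc3)c2)c1=O
A2 | alternative 1 | methyl methoxyacetate | COCC(=O)OC
A3 | alternative 1 | 3-[3-(benzyloxy)-4,5-dimethoxyphenyl]-5,7-dihydroxy-6-methoxy-4H-chromen-4-one | O=c1c(-c2cc(OC)c(OC)c(OCc3ccccc3)c2)coc2cc(O)c(OC)c(O)c12
A4 | alternative 2 | 7-(benzyloxy)-3-[3-(benzyloxy)-4,5-dimethoxyphenyl]-6-methoxy-4H-chromen-4-one | O=c1c(-c2cc(OC)c(OC)c(OCc3ccccc3)c2)coc2cc(OCc3ccccc3)c(OC)cc12
A5 | alternative 2 | 7-(benzyloxy)-3-[3-(benzyloxy)-4,5-dimethoxyphenyl]-5-hydroxy-6-methoxy-4H-chromen-4-one | O=c1c(-c2cc(OC)c(OC)c(OCc3ccccc3)c2)coc2cc(OCc3ccccc3)c(OC)c(O)c12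
A6 | alternative 3 | (Z)-3-[3,5-bis(benzyloxy)-4-methoxyphenoxy]-2-[3-(benzyloxy)-4,5-dimethoxyphenyl]prop-2-enoic acid | OC(=O)/C(=C\Oc1cc(OCc2ccccc2)c(OC)c(OCc2ccccc2)c1)c1cc(OC)c(OC)c(OCc2ccccc2)c1
A7 | alternative 3 | (Z)-3-[3,5-bis(benzyloxy)-4-methoxyphenoxy]-2-[3-(benzyloxy)-4,5-dimethoxyphenyl]prop-2-enoyl chloride | ClC(=O)/C(=C\Oc1cc(OCc2ccccc2)c(OC)c(OCc2ccccc2)c1)c1cc(OC)c(OC)c(OCc2ccccc2)c1
A8 | alternative 3 | 5,7-bis(benzyloxy)-3-[3-(benzyloxy)-4,5-dimethoxyphenyl]-6-methoxy-4H-chromen-4-one (same compound as 20) | O=c1c(-c2cc(OC)c(OC)c(OCc3ccccc3)c2)coc2cc(OCc3ccccc3)c(OC)c(OCc3ccccc3)c12
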